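**Plan**

- Both halves are (+)-catechin (1). The retrosynthesis cuts first the bond between C8 of ring A of the flavan unit and the benzylic diarylmethine carbon C-1 of the open (chalcane) unit, then the C-1–S bond of a thioether that stores the cation, and behind it the O1–C2 bond of ring C of a second catechin.
- Forward: one portion of 1 is benzylated and acetylated to give the C8 nucleophile. A second portion is opened at O1–C2 by ethanethiolate and peracetylated to give the electrophile. The chain is joined to C8 in step 5, then acetates and benzyl ethers are removed. No ring is built.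
- Enabling feature: C2 of catechin is benzylic to ring B, para to O4', and bound to the ring-A phenoxide O1, so ring C opens to a quinone methide. The same carbon is vicinal to O3, whose acetate later closes on it as a dioxolanium ion. C8 of ring A lies between O1 and O7 and para to O5.
- Stereochemistry: C2 and C3 of the flavan unit and the carbinol carbon of the open unit (C3 of the second catechin) come unchanged from 1. The diarylmethine centre is set in step 5, where both C-1 epimers of the thioether converge on one trans-dioxolanium ion that C8 opens with inversion (net retention relative to C2 of catechin).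
- Helpers: SEt (latent cation), acetates (silence rings A and B of the electrophile and participate at C-2), benzyl ethers (activate ring A and block the quinone methide of the nucleophile). All are removed in steps 6 and 7.

Key step: step 5

Remark: compounds 5 and 6 are carried as mixtures of C-1 epimers, so C-1 is written without a descriptor. DMTST = dimethyl(methylthio)sulfonium trifluoromethanesulfonate; DTBMP = 2,6-di-tert-butyl-4-methylpyridine.

**Route**

Step 1
Reactants: 1 (+)-catechin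
Product: 2 (2R,3S)-5,7-bis(benzyloxy)-2-[3,4-bis(benzyloxy)phenyl]chroman-3-ol
Conditions: BnBr (4.4 equiv), K2CO3, DMF, 0 °C to rt, N2
Reagents that add atoms: benzyl bromide, BrCc1ccccc1
Why: Williamson ether synthesis in which K2CO3 ionises only the four phenols, so the secondary 3-OH stays free and neither stereocentre is touched.

Step 2
Reactants: 2 (2R,3S)-5,7-bis(benzyloxy)-2-[3,4-bis(benzyloxy)phenyl]chroman-3-ol
Product: 3 (2R,3S)-5,7-bis(benzyloxy)-2-[3,4-bis(benzyloxy)phenyl]chroman-3-yl acetate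
Conditions: Ac2O, pyridine, DMAP (cat.), CH2Cl2, rt
Reagents that add atoms: acetic anhydride, CC(=O)OC(C)=O
Why: DMAP-catalysed O-acetylation caps the only hydroxyl of the arene partner, so that in step 5 it can react only through carbon.

Step 3
Reactants: 1 (+)-catechin
Product: 5 (2S)-1-(3,4-dihydroxyphenyl)-1-(ethylsulfanyl)-3-(2,4,6-trihydroxyphenyl)propan-2-ol as C-1 epimer mixture, via ring-opened para-quinone methide 4 (not isolated)
Conditions: EtSH (6 equiv), NaOH (aq, pH 12), degassed, N2, 23 to 40 °C; then HCl to pH 4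
Reagents that add atoms: ethanethiol, CCS
Why: Base-induced opening of ring C (the 4'-phenoxide of ring B expels the ring-A phenoxide O1 from C2) gives quinone methide 4, which the soft thiolate traps by thia-1,6-conjugate addition, the known base-mediated thiol cleavage of the pyran ring of flavan-3-ols; C3 of catechin becomes the (2S) carbinol untouched, and the new C-1 centre is not controlled because step 5 erases it.

Step 4
Reactants: 5 (2S)-1-(3,4-dihydroxyphenyl)-1-(ethylsulfanyl)-3-(2,4,6-trihydroxyphenyl)propan-2-ol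
Product: 6 (2S)-1-(3,4-diacetoxyphenyl)-1-(ethylsulfanyl)-3-(2,4,6-triacetoxyphenyl)propan-2-yl acetate as C-1 epimer mixture
Conditions: Ac2O, pyridine, DMAP (cat.), 0 °C to rt
Reagents that add atoms: acetic anhydride, CC(=O)OC(C)=O
Why: Exhaustive O-acetylation is fast and non-basic, so the latent quinone methide is not released, and it makes rings A and B inert as C- or O-nucleophiles while placing a participating ester next to C-1.

Step 5
Reactants: 6 (2S)-1-(3,4-diacetoxyphenyl)-1-(ethylsulfanyl)-3-(2,4,6-triacetoxyphenyl)propan-2-yl acetate; 3 (2R,3S)-5,7-bis(benzyloxy)-2-[3,4-bis(benzyloxy)phenyl]chroman-3-yl acetate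
Product: 8 (2R,3S)-3-acetoxy-5,7-bis(benzyloxy)-2-[3,4-bis(benzyloxy)phenyl]-8-[(1S,2S)-2-acetoxy-1-(3,4-diacetoxyphenyl)-3-(2,4,6-triacetoxyphenyl)propyl]chromane, via trans-dioxolanium triflate 7 (not isolated)
Conditions: 6, DMTST (1.05 equiv), DTBMP, 4 Å MS, CH2Cl2, −40 to −20 °C; then 3 (3 equiv), −40 to 0 °C
Reagents that add atoms: none
Why: DMTST sulfenylates the sulfide sulfur of 6, the vicinal C-2 acetate carbonyl expels the disulfide from C-1 to give the 2-methyl-1,3-dioxolan-2-ylium triflate 7, and C8 of 3 opens 7 at the benzylic carbon in a Friedel–Crafts alkylation while DTBMP takes up the acid. The closest known reaction type is the thiophilic activation of benzylic 4-thioethers of flavan-3-ols for interflavanyl C–C8 bond formation, combined with acyloxonium (neighbouring-group) control as in 1,2-trans C-aryl glycosylation and in the orthoester cyclisation of 1,3-diarylpropane-1,2-diols to 2,3-trans-flavan-3-ols. No ring of the product is closed; the temporary dioxolanium ring closes 5-exo-tet and is opened again. The new stereocentre C-1 is controlled by C-2: both C-1 epimers of 6 should drain, through exchange at the benzylic triflate and dimethylsulfonium stage, into the trans-4,5-disubstituted ion 7, and C8 enters anti to the departing ring oxygen to give the (1S,2S) unit. Site selectivity for C8 over C6 rests on C8 lying between O1 and the 7-benzyloxy group and para to the 5-benzyloxy group, the position at which this tetrabenzyl ether is normally brominated and alkylated. Chemoselectivity rests on the acetate shell of 6 (only sulfur reacts with the thiophile, rings A and B cannot act as nucleophiles) and on activating 6 before 3 is added.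

Step 6
Reactants: 8 (2R,3S)-3-acetoxy-5,7-bis(benzyloxy)-2-[3,4-bis(benzyloxy)phenyl]-8-[(1S,2S)-2-acetoxy-1-(3,4-diacetoxyphenyl)-3-(2,4,6-triacetoxyphenyl)propyl]chromane
Product: 9 (2R,3S)-5,7-bis(benzyloxy)-2-[3,4-bis(benzyloxy)phenyl]-8-[(1S,2S)-1-(3,4-dihydroxyphenyl)-2-hydroxy-3-(2,4,6-trihydroxyphenyl)propyl]chroman-3-ol
Conditions: NaOMe (10 equiv), degassed MeOH/THF, Ar, 0 °C to rt; then HCl to pH 4–5
Reagents that add atoms: none
Why: Zemplén transesterification removes all seven acetates, and it is run before debenzylation so that ring B of the flavan unit is still etherified and cannot open ring C through a quinone methide in base; no stereocentre is epimerisable.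

Step 7
Reactants: 9 (2R,3S)-5,7-bis(benzyloxy)-2-[3,4-bis(benzyloxy)phenyl]-8-[(1S,2S)-1-(3,4-dihydroxyphenyl)-2-hydroxy-3-(2,4,6-trihydroxyphenyl)propyl]chroman-3-ol
Product: 10 (2R,3S)-2-(3,4-dihydroxyphenyl)-8-[(1S,2S)-1-(3,4-dihydroxyphenyl)-2-hydroxy-3-(2,4,6-trihydroxyphenyl)propyl]chromane-3,5,7-triol (CNP0175733.2)
Conditions: H2 (1 atm), Pd(OH)2/C, THF/MeOH, rt
Reagents that add atoms: none
Why: Catalytic hydrogenolysis of the four aryl benzyl ethers under neutral conditions should leave the pyran C2–O1 bond, the diarylmethine bonds and all four stereocentres intact, as in the debenzylation of benzylated flavan-3-ol oligomers.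

**Compound list**

1 | (+)-catechin, (2R,3S)-2-(3,4-dihydroxyphenyl)chromane-3,5,7-triol | Oc1cc(O)c2c(c1)O[C@H](c1ccc(O)c(O)c1)[C@@H](O)C2 | starting material
2 | (2R,3S)-5,7-bis(benzyloxy)-2-[3,4-bis(benzyloxy)phenyl]chroman-3-ol | c1c(OCc4ccccc4)cc(OCc4ccccc4)c2c1O[C@H](c1ccc(OCc4ccccc4)c(OCc4ccccc4)c1)[C@@H](O)C2 | intermediate
3 | (2R,3S)-5,7-bis(benzyloxy)-2-[3,4-bis(benzyloxy)phenyl]chroman-3-yl acetate | c1c(OCc4ccccc4)cc(OCc4ccccc4)c2c1O[C@H](c1ccc(OCc4ccccc4)c(OCc4ccccc4)c1)[C@@H](OC(C)=O)C2 | intermediate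
4 | 2-hydroxy-4-[(2S)-2-hydroxy-3-(2,4,6-trihydroxyphenyl)propylidene]cyclohexa-2,5-dien-1-one (ring-opened para-quinone methide) | Oc1cc(O)c(C[C@H](O)C=C2C=CC(=O)C(O)=C2)c(O)c1 | intermediate
5 | (2S)-1-(3,4-dihydroxyphenyl)-1-(ethylsulfanyl)-3-(2,4,6-trihydroxyphenyl)propan-2-ol, C-1 epimer mixture | Oc1cc(O)c(C[C@H](O)C(SCC)c2ccc(O)c(O)c2)c(O)c1 | intermediate
6 | (2S)-1-(3,4-diacetoxyphenyl)-1-(ethylsulfanyl)-3-(2,4,6-triacetoxyphenyl)propan-2-yl acetate, C-1 epimer mixture | CC(=O)Oc1cc(OC(C)=O)c(C[C@H](OC(C)=O)C(SCC)c2ccc(OC(C)=O)c(OC(C)=O)c2)c(OC(C)=O)c1 | intermediate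
7 | (4S,5S)-4-(3,4-diacetoxyphenyl)-2-methyl-5-[(2,4,6-triacetoxyphenyl)methyl]-1,3-dioxolan-2-ylium trifluoromethanesulfonate (trans) | CC(=O)Oc1cc(OC(C)=O)c(C[C@@H]2OC(C)=[O+][C@H]2c2ccc(OC(C)=O)c(OC(C)=O)c2)c(OC(C)=O)c1.[O-]S(=O)(=O)C(F)(F)F | intermediate
8 | (2R,3S)-3-acetoxy-5,7-bis(benzyloxy)-2-[3,4-bis(benzyloxy)phenyl]-8-[(1S,2S)-2-acetoxy-1-(3,4-diacetoxyphenyl)-3-(2,4,6-triacetoxyphenyl)propyl]chromane | CC(=O)Oc1cc(OC(C)=O)c(C[C@H](OC(C)=O)[C@@H](c2ccc(OC(C)=O)c(OC(C)=O)c2)c2c(OCc4ccccc4)cc(OCc4ccccc4)c3c2O[C@H](c2ccc(OCc4ccccc4)c(OCc4ccccc4)c2)[C@@H](OC(C)=O)C3)c(OC(C)=O)c1 | intermediate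
9 | (2R,3S)-5,7-bis(benzyloxy)-2-[3,4-bis(benzyloxy)phenyl]-8-[(1S,2S)-1-(3,4-dihydroxyphenyl)-2-hydroxy-3-(2,4,6-trihydroxyphenyl)propyl]chroman-3-ol | Oc1cc(O)c(C[C@H](O)[C@@H](c2ccc(O)c(O)c2)c2c(OCc4ccccc4)cc(OCc4ccccc4)c3c2O[C@H](c2ccc(OCc4ccccc4)c(OCc4ccccc4)c2)[C@@H](O)C3)c(O)c1 | intermediate
10 | (2R,3S)-2-(3,4-dihydroxyphenyl)-8-[(1S,2S)-1-(3,4-dihydroxyphenyl)-2-hydroxy-3-(2,4,6-trihydroxyphenyl)propyl]chromane-3,5,7-triol | Oc1cc(O)c(C[C@H](O)[C@@H](c2ccc(O)c(O)c2)c2c(O)cc(O)c3c2O[C@H](c2ccc(O)c(O)c2)[C@@H](O)C3)c(O)c1 | target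

**Step count**

Total steps: 7. Longest linear sequence: 5 steps (1 → 5 → 6 → 8 → 9 → 10; the branch 1 → 2 → 3 → 8 → 9 → 10 is equally long).

**Steps most likely to fail**

Step 5. What may go wrong: incomplete funnelling of the two C-1 epimers (a stereospecific double inversion through a cis-dioxolanium ion would carry the epimer ratio of 6 into the product), slow ionisation because ring B is deactivated by its acetates, or attack through C6. The fallback sets out from 5 and comes back at 10. It exchanges the acetate shell for benzyl ethers, so that ring B stabilises a free benzylic cation and the ionisation is SN1 and convergent. Compound 5 is perbenzylated (BnBr, K2CO3, DMF) to (2S)-1-[3,4-bis(benzyloxy)phenyl]-1-(ethylsulfanyl)-3-[2,4,6-tris(benzyloxy)phenyl]propan-2-ol F1 and acetylated (Ac2O, pyridine) to (2S)-1-[3,4-bis(benzyloxy)phenyl]-1-(ethylsulfanyl)-3-[2,4,6-tris(benzyloxy)phenyl]propan-2-yl acetate F2. This is coupled with 3 (5 equiv, DMTST, DTBMP, CH2Cl2, −78 to −30 °C) to (2R,3S)-3-acetoxy-5,7-bis(benzyloxy)-2-[3,4-bis(benzyloxy)phenyl]-8-{(1S,2S)-2-acetoxy-1-[3,4-bis(benzyloxy)phenyl]-3-[2,4,6-tris(benzyloxy)phenyl]propyl}chromane F3. Deacetylation (NaOMe, MeOH/THF) gives (2R,3S)-5,7-bis(benzyloxy)-2-[3,4-bis(benzyloxy)phenyl]-8-{(1S,2S)-1-[3,4-bis(benzyloxy)phenyl]-2-hydroxy-3-[2,4,6-tris(benzyloxy)phenyl]propyl}chroman-3-ol F4, and hydrogenolysis (H2, Pd(OH)2/C) gives 10. The excess of 3 is needed here because ring A of the electrophile is itself nucleophilic.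

Step 3. What may go wrong: intramolecular C-alkylation of the quinone methide by ring A (catechinic-acid-type rearrangement), air oxidation of the polyphenolate, or incomplete capture by the thiolate. The fallback sets out from 1 and comes back at 8. It opens ring C from the acid side instead. Compound 1 is peracetylated (Ac2O, pyridine) to (2R,3S)-5,7-diacetoxy-2-(3,4-diacetoxyphenyl)chroman-3-yl acetate F5. In HBr/AcOH with Ac2O the 3-acetoxy group, antiperiplanar to C2–O1 in the trans-2,3 ring C, assists cleavage of the protonated benzylic aryl ether; bromide takes the benzylic carbon and Ac2O caps the liberated ring-A phenol. This gives (2S)-1-bromo-1-(3,4-diacetoxyphenyl)-3-(2,4,6-triacetoxyphenyl)propan-2-yl acetate F6 as C-1 epimer mixture. Abstraction of bromide with AgOTf (AgOSO2CF3; DTBMP, CH2Cl2, −40 °C) in a Koenigs–Knorr-type activation gives the same ion 7, which is coupled with 3 to 8.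

Step 6. What may go wrong: oxidative degradation of the electron-rich pentaphenolate in methoxide, or incomplete cleavage of the two secondary acetates. The fallback sets out from 8 and comes back at 10. It reverses the order and removes the acetates under acid, so that no phenoxide is ever formed. Hydrogenolysis of 8 (H2, Pd(OH)2/C, THF/MeOH) gives (2R,3S)-8-[(1S,2S)-2-acetoxy-1-(3,4-diacetoxyphenyl)-3-(2,4,6-triacetoxyphenyl)propyl]-2-(3,4-dihydroxyphenyl)-5,7-dihydroxychroman-3-yl acetate F7. Acid-catalysed methanolysis (HCl in MeOH, made from AcCl, rt, Ar) then gives 10.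

**Further compounds**

F1 | step 5 | (2S)-1-[3,4-bis(benzyloxy)phenyl]-1-(ethylsulfanyl)-3-[2,4,6-tris(benzyloxy)phenyl]propan-2-ol | O(Cc1ccccc1)c1cc(OCc2ccccc2)c(C[C@H](O)C(SCC)c2ccc(OCc3ccccc3)c(OCc3ccccc3)c2)c(OCc2ccccc2)c1
F2 | step 5 | (2S)-1-[3,4-bis(benzyloxy)phenyl]-1-(ethylsulfanyl)-3-[2,4,6-tris(benzyloxy)phenyl]propan-2-yl acetate | O(Cc1ccccc1)c1cc(OCc2ccccc2)c(C[C@H](OC(C)=O)C(SCC)c2ccc(OCc3ccccc3)c(OCc3ccccc3)c2)c(OCc2ccccc2)c1
F3 | step 5 | (2R,3S)-3-acetoxy-5,7-bis(benzyloxy)-2-[3,4-bis(benzyloxy)phenyl]-8-{(1S,2S)-2-acetoxy-1-[3,4-bis(benzyloxy)phenyl]-3-[2,4,6-tris(benzyloxy)phenyl]propyl}chromane | O(Cc1ccccc1)c1cc(OCc2ccccc2)c(C[C@H](OC(C)=O)[C@@H](c2ccc(OCc3ccccc3)c(OCc3ccccc3)c2)c2c(OCc4ccccc4)cc(OCc4ccccc4)c3c2O[C@H](c2ccc(OCc4ccccc4)c(OCc4ccccc4)c2)[C@@H](OC(C)=O)C3)c(OCc2ccccc2)c1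
F4 | step 5 | (2R,3S)-5,7-bis(benzyloxy)-2-[3,4-bis(benzyloxy)phenyl]-8-{(1S,2S)-1-[3,4-bis(benzyloxy)phenyl]-2-hydroxy-3-[2,4,6-tris(benzyloxy)phenyl]propyl}chroman-3-ol | O(Cc1ccccc1)c1cc(OCc2ccccc2)c(C[C@H](O)[C@@H](c2ccc(OCc3ccccc3)c(OCc3ccccc3)c2)c2c(OCc4ccccc4)cc(OCc4ccccc4)c3c2O[C@H](c2ccc(OCc4ccccc4)c(OCc4ccccc4)c2)[C@@H](O)C3)c(OCc2ccccc2)c1
F5 | step 3 | (2R,3S)-5,7-diacetoxy-2-(3,4-diacetoxyphenyl)chroman-3-yl acetate | CC(=O)Oc1cc(OC(C)=O)c2c(c1)O[C@H](c1ccc(OC(C)=O)c(OC(C)=O)c1)[C@@H](OC(C)=O)C2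
F6 | step 3 | (2S)-1-bromo-1-(3,4-diacetoxyphenyl)-3-(2,4,6-triacetoxyphenyl)propan-2-yl acetate, C-1 epimer mixture | CC(=O)Oc1cc(OC(C)=O)c(C[C@H](OC(C)=O)C(Br)c2ccc(OC(C)=O)c(OC(C)=O)c2)c(OC(C)=O)c1
F7 | step 6 | (2R,3S)-8-[(1S,2S)-2-acetoxy-1-(3,4-diacetoxyphenyl)-3-(2,4,6-triacetoxyphenyl)propyl]-2-(3,4-dihydroxyphenyl)-5,7-dihydroxychroman-3-yl acetate | CC(=O)Oc1cc(OC(C)=O)c(C[C@H](OC(C)=O)[C@@H](c2ccc(OC(C)=O)c(OC(C)=O)c2)c2c(O)cc(O)c3c2O[C@H](c2ccc(O)c(O)c2)[C@@H](OC(C)=O)C3)c(OC(C)=O)c1
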